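Amounts opened the meeting: the flask charges the substrate pair as Sunday's run did, but holds 3.00 equiv of solid reagent against Sunday's 4.2 equiv.

| setting | Sunday's | Wednesday's | flask |
|---|---|---|---|
| left-handed substrate | 0.50 M | 0.25 M | 0.50 M |
| right-handed substrate | 0.50 M | 0.25 M | 0.50 M |
| solid reagent | 4.2 equiv | 3 equiv | 3.00 equiv |
| remark | run made earlier | run made earlier |  |
| time |  |  | 1.5 h |

| run | time / min | left-handed product / % |
|---|---|---|
| Sunday's | 8.00 | 1.0 |
| Sunday's | 12.0 | 1.8 |
| Sunday's | 20.0 | 3.3 |
| Sunday's | 30.0 | 5.3 |
| Sunday's | 50.0 | 7.8 |
| Sunday's | 90.0 | 12.3 |
| Wednesday's | 20.0 | 5.6 |
| Wednesday's | 40.0 | 10.7 |
| Wednesday's | 50.0 | 12.0 |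
| Wednesday's | 80.0 | 15.8 |
| Wednesday's | 90.0 | 16.1 |

(each reading ± 0.3 percentage points)

- coupling partner is single-handed; left-handed substrate and right-handed substrate are mirror images of each other, charged as a racemate, each of them at the stated concentration
- given per volume of solution although it is solid: solid reagent
- at the start none of the solid reagent is in solution
- the handed part of coupling partner does not stay in what it makes, so the products of the two hands are mirror images too

1. amount of left-handed product at 1.5 h, in percent of the left-handed substrate and right-handed substrate together charged
2. the change that raises the amount of left-handed product at 1.5 h, in percent of the left-handed substrate and right-handed substrate together charged most ("none" if none brings more than 2 percentage points) (alpha / delta / none)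
3. amount of left-handed product at 1.5 h, in percent of the left-handed substrate and right-handed substrate together charged, after delta

- alpha: doubling the solubility of the solid reagent, all else as stated
- delta: doubling the dissolution coefficient of the solid reagent, all else as stated

The chair asked whether that difference in solid counts. One member took the coupling partner to be the dissolved solid reagent, and assumed that in these flasks a solid still present acts the same whatever its amount. She then took Sunday's 12.3% at 90.0 min, doubled it for the product of the other hand, and converted it to equivalents. That gave a draw D of 16.4%, D being the share of the charged solid that both products take if the two hands keep pace. Because D is below one, she argued, solid remains at the asked time and is not the limiting reagent, so the flask should read as Sunday did, 12.3%.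

A second member objected that Wednesday's run changes strength and load together. The first member answered that its draw, 21.5%, is below one as well.

The forecast gave less, 11.7%, with alpha as best change and 15.5% after delta, noting: “Solid load seems to matter little, since the solid is in large excess”.

The flask gave 12.4%. The best change was alpha, adding 8 percentage points against 5.7 points for delta, which reached 18.1%.

    coupling partner + left-handed substrate → left-handed product (k = 0.470 L mol⁻¹ min⁻¹)
    coupling partner + right-handed substrate → right-handed product (k = 0.220 L mol⁻¹ min⁻¹)
    left-handed substrate ⇌ achiral form (K = 0.900, k = 0.0490 min⁻¹)
    right-handed substrate ⇌ achiral form (K = 0.900, k = 0.0490 min⁻¹)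
    achiral form → waste (k = 0.00190 min⁻¹)
    solid reagent ⇌ coupling partner, rate k6*(cs6 - [coupling partner]) while solid is left; crystals form when [coupling partner] > cs6 (solubility = 0.0960 M, k = 0.0420 min⁻¹)
    coupling partner ⇌ dormant form (K = 0.450, k = 0.0270 min⁻¹)
    achiral form → decomposed reagent (k = 0.110 min⁻¹)

The flask had lost 17.3% of its solid reagent at 1.50 h, against D of 16.4%, though the hands did not keep pace there: right-handed product stood at 6.47% against 12.4% of left-handed product. A neighbouring flask charged 1.20 equiv, with other charges and the time held. Scaling D to that charge gives 41.0%, still below one, which again points to Sunday's reading. That neighbouring flask gave 12.4% of left-handed product, with 56.7% of its solid reagent remaining at 1.50 h.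

(The readings are simulated for an exercise; scatter was added.)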